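# Proposed synthesis of 5,6,2'-trihydroxy-7,8,6'-trimethoxyflavone (26) by aryne insertion into an arylpropiolic acid

## The problem

- Target 26 is a flavone whose ring A is a hexasubstituted benzene (C4a acyl, C5 and C6 hydroxyl, C7 and C8 methoxy, C8a ring oxygen) fused to the pyranone ring C. C2 carries ring B, which has oxygen on both ortho positions (2'-OH, 6'-OMe).
- There is no stereogenic centre, and the C2–C1' axis is flanked on the chromone side only by O1 and C3–H, so it is not configurationally stable. The task is one of regiochemistry and oxygen differentiation, with no stereocontrol to arrange.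
- Three of the six peripheral oxygens are methyl ethers and three are free hydroxyls, and on ring A the pattern OH, OH, OMe, OMe changes in the middle of four contiguous positions. Global methylation or demethylation is therefore useless; each methyl group must be present from the start or be put on one defined oxygen.
- The 5,6-catechol is oxidised easily to the ortho-quinone, especially in base. Fully oxygenated 5-hydroxyflavones open in strong alkali and isomerise in strong acid (Wessely–Moser), so the catechol should be unveiled last under neutral conditions.
- The classical flavone constructions would need a hexasubstituted 2-hydroxyacetophenone and its acylation by a di-ortho-substituted benzoyl unit, both at hindered carbonyls.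
- The enabling feature is that O1 and the C4 acyl carbon sit on adjacent carbons, C8a and C4a. This is the pattern left when an aryne inserts into the C–O bond of a carboxylic acid. If C8 carries hydrogen, the aryne across C4a–C8a has oxygen on the C5 side only and is polarised in one sense.
- The price is that the C8 oxygen must be added afterwards. C8 is then the only free ring A position and lies para to the 5-hydroxyl, which a para-selective phenol oxidation can use. Addition of an oxygen nucleophile to the derived 5,6-quinone is not relied on, because C8 in that quinone is the β-carbon of the C7 enol ether and the doubly activated C8a would compete.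

## Retrosynthesis

**26 from 25.** The two O–benzyl bonds at O6 and O2' are cut. Both non-chelated free phenols of the target are carried as benzyl ethers so that a single neutral hydrogenolysis ends the route and the catechol never sees base or Lewis acid. The forward step must remove two benzyl groups without reducing the C2–C3 double bond.

**25 from 22 through 24.** The C8–O bond and its methyl group are cut. The oxygen is introduced para to the free 5-hydroxyl of 22 by Elbs persulfate oxidation to hydroquinone 24, and the new 8-hydroxyl is methylated selectively because the 5-hydroxyl is hydrogen-bonded to the C4 carbonyl. Electrophilic halogenation at C8 is the neighbouring option, but ring B is an activated resorcinol diether and could compete, whereas the persulfate reaction is tied to the phenoxide and can only go to C8. Compound 22 has C8–H, which is what allows a regiodefined aryne. The forward reaction needs a free 5-hydroxyl and a base-stable ether at O6.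

**22 from 20 through 21.** This is a protecting-group exchange: the O6 benzyl ether is cut back to catechol 21, and 21 to the diphenylmethylene ketal 20. The two hydroxyls of 21 are differentiated by the chelation of the 5-hydroxyl, so one equivalent of alkylating agent should go to O6. The ketal is preferred over benzyl ethers in the earlier stages because the ring A fragment must pass through an aryllithium, and the ketal has no benzylic hydrogen and protects both oxygens in one step. The cost is two steps of exchange.

**20 from 12 and 17 (key disconnection).** O1–C8a, C4–C4a and O1–C2 are cut at once, which removes every bond of ring C that touches ring A or the ring oxygen. A diketone cyclodehydration would instead demand a hexasubstituted hydroxyacetophenone and a hindered acyl transfer. Here the flavone falls into a tetrasubstituted silyl triflate 12 and an arylpropiolic acid 17 that already contains C2, C3 and C4. The forward reaction must: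
- add the carboxylate oxygen to C8a and not C4a;
- transfer the acyl group to C4a faster than the aryl anion is protonated;
- close ring C in the 6-endo sense.

**12 from 5 through 6 and 10.** The O–triflyl and C–Si bonds are cut. The triflate oxygen is the oxygen of phenol 5, and the silyl group is placed on the only free position ortho to it by carbamate-directed lithiation of 6. Ortho-bromination of 5 followed by silyl migration is the alternative and is kept as a fallback, since its regiochemistry is less certain than that of the metalation.

**5 from 1 and 2 through 3.** The phenol C–O bond is traced to the formyl group of 3 (Baeyer–Villiger oxidation), and the ketal to dichlorodiphenylmethane 2. Aldehyde 1 already holds the ring A pattern: its 4-methoxy group becomes the 7-methoxy group, its 2,3-diol the 5,6-diol, and its formyl carbon marks the future C4a.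

**17 from 13 through 14 and 15.** The carboxyl C–C bond is cut (carboxylation of alkyne 15), the alkyne is traced to the aldehyde of 14 by one-carbon homologation, and 14 to 13 by benzylation. The hindered C2–C1' bond of the flavone is already present in 13 as the aryl–formyl bond, so no coupling at a di-ortho-substituted carbon is needed.

## Roads not taken

**Alternative 1:** The cut runs through ring A itself (C5–C6, flavone numbering). A 4-alkenyl-4-hydroxycyclobutenone, assembled from a squaric ester and an α-metalated β-benzyloxyacrylate, would be heated in toluene. Electrocyclic opening gives a dienylketene that closes by 6π electrocyclisation and tautomerises to methyl 6-(benzyloxy)-2,5-dihydroxy-3,4-dimethoxybenzoate A1.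
- Merits: A1 has every ring A substituent in place and correctly differentiated (methoxy groups at the future C7 and C8, benzyl on the C5 oxygen, free hydroxyls at C6 and C8a). There is no aryne regiochemistry and no late oxidation at C8. In certainty of the oxygen pattern this road is better than the chosen one.
- Weak points: A1 is a benzoate flanked on both sides. Turning it into the flavone needs a Claisen-type condensation or an acetophenone and acyl-transfer sequence at that doubly ortho-substituted carbonyl, with an equally hindered ring B partner. The two para hydroxyls of A1 must be told apart, and the hydroquinone is oxidation-prone.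
- Comparison: the whole flavone construction would still lie ahead once ring A is complete. The chosen plan pays with a five-step endgame that includes a persulfate oxidation of modest efficiency. Against that it forms ring C and joins ring B in one step from fragments made in five and three steps.

**Alternative 2:** The cut is the C2–C1' bond. A 2-bromoaryl ester of the fully oxygenated ring A chromone-3-carboxylic acid would undergo palladium-catalysed direct arylation (Pd(OAc)2, PCy3·HBF4, K2CO3, pivalic acid) at the chromone C2–H. This closes a temporary six-membered lactone and gives the 3,2'-lactone of 5,6-(diphenylmethylenedioxy)-2'-hydroxy-7,8,6'-trimethoxyflavone-3-carboxylic acid A2. Lactone hydrolysis and decarboxylation would then reveal the 2'-hydroxyl and C3–H.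
- Merits: the most hindered bond is made intramolecularly, the tether leaves no trace, ring B never needs a protecting group, and the C8 methoxy group is present before the coupling. In these respects it is better than the chosen plan.
- Weak points: the key step forms one bond and presupposes the complete 5,6,7,8-oxygenated chromone, so the hexasubstituted ring A and ring C must first be built by a classical sequence, which is the hard part of the problem. 3-Acylchromones are strong acceptors at C2, and carbonate or pivalate at direct-arylation temperatures can open the pyranone or cleave the aryl ester. Oxidative addition must occur at a bromide between two ortho substituents.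
- Comparison: the chosen plan makes ring C instead of assuming it. It never has to form the C2–C1' bond under hindrance, since that bond comes from the formyl carbon of 13.

**Alternative 3:** The cuts are C4a–C5 and O1–C2. Methanolic hydroxide would open a 4-pyranone that masks a polyketide chain; the C4a carbanion attacks the terminal ester to close ring A, and acidification re-closes ring C. The product is 2-[2-(benzyloxy)-6-methoxyphenyl]-5,7-dihydroxy-6,8-dimethoxy-4H-chromen-4-one A3.
- Merits: rings A and C arise in one operation with all four ring A oxygens present. Ring A of A3 is symmetric about the C4a–C7 axis, so closure through either phenol gives the same flavone. No aryne, metalation or late oxidation is involved, and ring construction is more economical than in the chosen plan.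
- Weak points: the pattern delivered is 5,7-dihydroxy-6,8-dimethoxy, whereas the target needs hydroxyl at C6 and methoxy at C7. The 7-hydroxyl could be methylated selectively, but the 6-methoxy group would then have to be cleaved in the presence of the 7-, 8- and 6'-methoxy groups and the benzyl ether, which rests on Lewis-acid chelation and is uncertain. The pyranone precursor with two α-methoxy groups and a terminal ester is itself a multistep target.
- Comparison: in the chosen plan no methyl group ever has to be removed or moved. Two of the three methyl ethers come with the commercial aldehydes 1 and 13, and only the C8 methoxy group is added.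

Key step: step 9

Remark on numbering: ring A atoms are referred to by flavone numbering also before ring C exists; in the benzodioxole names, C4 is the future C4a and C5 the future C8a.

## Route

Step 1
Reactants: 1 2,3-dihydroxy-4-methoxybenzaldehyde; 2 dichlorodiphenylmethane
Product: 3 7-methoxy-2,2-diphenyl-1,3-benzodioxole-4-carbaldehyde
Conditions: Ph2CCl2 (1.2 equiv), Ph2O, 175 °C
Reagents that add atoms: none
Why: Thermal double O-alkylation of the catechol by the gem-dichloride with loss of HCl (ketalisation), a standard protection of catechol aldehydes and 2,3-dihydroxybenzoates; the ketal has no benzylic hydrogen and therefore tolerates the later organolithium step.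

Step 2
Reactants: 3 7-methoxy-2,2-diphenyl-1,3-benzodioxole-4-carbaldehyde
Product: 5 7-methoxy-2,2-diphenyl-1,3-benzodioxol-4-ol, via formate ester 4 (not isolated)
Conditions: mCPBA, CH2Cl2, 0 °C to rt; aq. NaHCO3 wash; then K2CO3 (cat.), MeOH, rt
Reagents that add atoms: 3-chloroperoxybenzoic acid, O=C(OO)c1cccc(Cl)c1
Why: Baeyer–Villiger (Dakin-type) oxidation of an electron-rich benzaldehyde; aryl migration is favoured by the ortho ketal oxygen and the para methoxy group, and the resulting formate is cleaved by mild methanolysis that leaves the ketal intact.

Step 3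
Reactants: 5 7-methoxy-2,2-diphenyl-1,3-benzodioxol-4-ol
Product: 6 7-methoxy-2,2-diphenyl-1,3-benzodioxol-4-yl N-(propan-2-yl)carbamate
Conditions: iPrNCO, Et3N (cat.), CH2Cl2, rt
Reagents that add atoms: isopropyl isocyanate, CC(C)N=C=O
Why: Base-catalysed addition of the phenol to the isocyanate gives the N-isopropyl carbamate, a strong ortho-directing group that can later be removed under mild basic conditions.

Step 4
Reactants: 6 7-methoxy-2,2-diphenyl-1,3-benzodioxol-4-yl N-(propan-2-yl)carbamate
Product: 10 7-methoxy-2,2-diphenyl-5-(trimethylsilyl)-1,3-benzodioxol-4-yl N-(propan-2-yl)carbamate, via N-silyl carbamate 7 (not isolated), via aryllithium 8 (not isolated), via N-silyl C-silyl carbamate 9 (not isolated)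
Conditions: TBSOTf, TMEDA, Et2O, 0 °C to rt; n-BuLi (2 equiv), TMEDA, −78 °C; TMSCl, −78 °C to rt; aq. NaHSO4 work-up
Reagents that add atoms: chlorotrimethylsilane, C[Si](C)(C)Cl
Why: Directed ortho-metalation; in situ N-silylation masks the N–H, the carbamate then directs lithiation to its only free ortho position (the future C8a) in preference to the position beside the weaker methoxy director, and quenching with TMSCl at −78 °C forestalls anionic ortho-Fries migration. The N–Si bond is hydrolysed on work-up.

Step 5
Reactants: 10 7-methoxy-2,2-diphenyl-5-(trimethylsilyl)-1,3-benzodioxol-4-yl N-(propan-2-yl)carbamate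
Product: 12 7-methoxy-2,2-diphenyl-5-(trimethylsilyl)-1,3-benzodioxol-4-yl trifluoromethanesulfonate, via silylphenol 11 (not isolated)
Conditions: DBU, Et2NH, MeCN, 40 °C; then PhNTf2, rt
Reagents that add atoms: N-phenylbis(trifluoromethanesulfonimide), O=S(=O)(N(c1ccccc1)S(=O)(=O)C(F)(F)F)C(F)(F)F
Why: DBU-induced E1cB cleavage of the N–H carbamate releases the phenoxide and isopropyl isocyanate, which diethylamine scavenges as the urea; the phenoxide is triflated in the same flask, the standard way to 2-silylaryl triflates.

Step 6
Reactants: 13 2-hydroxy-6-methoxybenzaldehyde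
Product: 14 2-(benzyloxy)-6-methoxybenzaldehyde
Conditions: BnBr, K2CO3, DMF, 60 °C
Reagents that add atoms: benzyl bromide, BrCc1ccccc1
Why: Williamson etherification of the chelated phenol in a dipolar aprotic solvent; benzyl is chosen so that the ring B phenol is released in the final hydrogenolysis.

Step 7
Reactants: 14 2-(benzyloxy)-6-methoxybenzaldehyde
Product: 15 1-(benzyloxy)-2-ethynyl-3-methoxybenzene
Conditions: dimethyl (1-diazo-2-oxopropyl)phosphonate, K2CO3, MeOH, rt
Reagents that add atoms: dimethyl (1-diazo-2-oxopropyl)phosphonate, CC(=O)C(=[N+]=[N-])P(=O)(OC)OC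
Why: Seyferth–Gilbert homologation with the Ohira–Bestmann reagent; methoxide liberates the diazomethylphosphonate anion, olefination gives a diazoalkene that loses N2, and a 1,2-shift in the alkylidene carbene gives the terminal alkyne under conditions that spare both ethers.

Step 8
Reactants: 15 1-(benzyloxy)-2-ethynyl-3-methoxybenzene
Product: 17 3-[2-(benzyloxy)-6-methoxyphenyl]prop-2-ynoic acid, via lithium acetylide 16 (not isolated)
Conditions: n-BuLi, THF, −78 °C; CO2, −78 °C to 0 °C; cold 1 M HCl work-up
Reagents that add atoms: carbon dioxide, O=C=O
Why: Deprotonation of the terminal alkyne and carboxylation of the lithium acetylide; cold acidification avoids decarboxylation of the electron-rich arylpropiolic acid.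

Step 9
Reactants: 12 7-methoxy-2,2-diphenyl-5-(trimethylsilyl)-1,3-benzodioxol-4-yl trifluoromethanesulfonate; 17 3-[2-(benzyloxy)-6-methoxyphenyl]prop-2-ynoic acid
Product: 20 2-[2-(benzyloxy)-6-methoxyphenyl]-5,6-(diphenylmethylenedioxy)-7-methoxy-4H-chromen-4-one, via aryne 18 (not isolated), via hydroxyaryl ynone 19 (not isolated)
Conditions: 12 (1.5 equiv), CsF (4 equiv), THF, 125 °C, sealed tube
Reagents that add atoms: none
Why: Fluoride attacks silicon and triflate leaves, generating aryne 18 across C4a–C8a. Its only flanking heteroatom is the ketal oxygen on C5, whose inductive pull makes C8a the flatter and more electrophilic terminus, so the cesium carboxylate of 17 bonds through oxygen to C8a and the aryl anion develops at C4a beside that oxygen. The anion adds to the neighbouring ester carbonyl through a four-membered transition structure and the acyl C–O bond breaks, which amounts to insertion of the aryne into the carboxylic C–O bond and gives the phenoxide of ynone 19 with C4–C4a formed and O1 on C8a. The phenoxide then adds to the ynone β-carbon C2 in a 6-endo-dig oxa-Michael closure of ring C, and protonation at C3 gives 20. The closest known reaction type is the fluoride-mediated insertion of arynes into carboxylic acids to give 2-hydroxyaryl ketones, which with arylpropiolic acids runs on to flavones. No stereocentre is formed. The step needs addition at C8a (secured by the absence of a C8 substituent), acyl transfer faster than protonation of the aryl anion (favoured by the hot aprotic medium and the proximity of the ester), and 6-endo over 5-exo closure (favoured by the conjugate polarisation of the ynone).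

Step 10
Reactants: 20 2-[2-(benzyloxy)-6-methoxyphenyl]-5,6-(diphenylmethylenedioxy)-7-methoxy-4H-chromen-4-one
Product: 21 2-[2-(benzyloxy)-6-methoxyphenyl]-5,6-dihydroxy-7-methoxy-4H-chromen-4-one
Conditions: AcOH/H2O (4:1), 100 °C, under N2
Reagents that add atoms: none
Why: Acid hydrolysis of the diphenylmethylene ketal through the stabilised aryloxy(diphenyl)carbenium ion; aryl benzyl and methyl ethers are stable in hot aqueous acetic acid, which is too weak an acid to cause Wessely–Moser isomerisation.

Step 11
Reactants: 21 2-[2-(benzyloxy)-6-methoxyphenyl]-5,6-dihydroxy-7-methoxy-4H-chromen-4-one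
Product: 22 6-(benzyloxy)-2-[2-(benzyloxy)-6-methoxyphenyl]-5-hydroxy-7-methoxy-4H-chromen-4-one
Conditions: BnBr (1.1 equiv), K2CO3, acetone, 56 °C, under N2
Reagents that add atoms: benzyl bromide, BrCc1ccccc1
Why: Selective Williamson benzylation of the 6-hydroxyl; the 5-hydroxyl is held in a hydrogen bond to the C4 carbonyl and is far less nucleophilic, the established basis of partial alkylation in 5-hydroxyflavones.

Step 12
Reactants: 22 6-(benzyloxy)-2-[2-(benzyloxy)-6-methoxyphenyl]-5-hydroxy-7-methoxy-4H-chromen-4-one
Product: 24 6-(benzyloxy)-2-[2-(benzyloxy)-6-methoxyphenyl]-5,8-dihydroxy-7-methoxy-4H-chromen-4-one, via aryl sulfate 23 (not isolated)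
Conditions: K2S2O8, aq. KOH, pyridine, 5 °C to rt; then 2 M HCl, Na2SO3, 80 °C
Reagents that add atoms: potassium peroxodisulfate, [K+].[K+].[O-]S(=O)(=O)OOS(=O)(=O)[O-]
Why: Elbs persulfate oxidation; the 5-phenoxide attacks the peroxide oxygen through its para carbon C8, the only unsubstituted ring A position, and the aryl sulfate is hydrolysed by acid to the hydroquinone while sulfite keeps it reduced. This is the classical nuclear oxidation of 5-hydroxyflavones to 5,8-dihydroxyflavones.

Step 13
Reactants: 24 6-(benzyloxy)-2-[2-(benzyloxy)-6-methoxyphenyl]-5,8-dihydroxy-7-methoxy-4H-chromen-4-one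
Product: 25 6-(benzyloxy)-2-[2-(benzyloxy)-6-methoxyphenyl]-5-hydroxy-7,8-dimethoxy-4H-chromen-4-one
Conditions: Me2SO4 (1.05 equiv), K2CO3, acetone, 56 °C, under N2
Reagents that add atoms: dimethyl sulfate, COS(=O)(=O)OC
Why: Selective O-methylation of the free 8-hydroxyl; the chelated 5-hydroxyl does not react with one equivalent of alkylating agent under carbonate conditions, and the inert atmosphere prevents oxidation of the hydroquinone to the 5,8-quinone.

Step 14
Reactants: 25 6-(benzyloxy)-2-[2-(benzyloxy)-6-methoxyphenyl]-5-hydroxy-7,8-dimethoxy-4H-chromen-4-one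
Product: 26 5,6-dihydroxy-2-(2-hydroxy-6-methoxyphenyl)-7,8-dimethoxy-4H-chromen-4-one
Conditions: H2 (1 atm), Pd/C (palladium on carbon), EtOAc/MeOH, rt
Reagents that add atoms: none
Why: Hydrogenolysis of both aryl benzyl ethers under neutral conditions; the flavone C2–C3 double bond and the methyl ethers are expected to survive at ambient pressure, and the catechol is released only in this last step.

## Compound list

1 | 2,3-dihydroxy-4-methoxybenzaldehyde | COc1ccc(C=O)c(O)c1O | starting material
2 | dichlorodiphenylmethane | ClC(Cl)(c1ccccc1)c1ccccc1 | starting material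
3 | 7-methoxy-2,2-diphenyl-1,3-benzodioxole-4-carbaldehyde | COc1ccc(C=O)c2OC(c3ccccc3)(c3ccccc3)Oc12 | intermediate
4 | 7-methoxy-2,2-diphenyl-1,3-benzodioxol-4-yl formate | COc1ccc(OC=O)c2OC(c3ccccc3)(c3ccccc3)Oc12 | intermediate
5 | 7-methoxy-2,2-diphenyl-1,3-benzodioxol-4-ol | COc1ccc(O)c2OC(c3ccccc3)(c3ccccc3)Oc12 | intermediate
6 | 7-methoxy-2,2-diphenyl-1,3-benzodioxol-4-yl N-(propan-2-yl)carbamate | COc1ccc(OC(=O)NC(C)C)c2OC(c3ccccc3)(c3ccccc3)Oc12 | intermediate
7 | 7-methoxy-2,2-diphenyl-1,3-benzodioxol-4-yl N-(tert-butyldimethylsilyl)-N-(propan-2-yl)carbamate | COc1ccc(OC(=O)N(C(C)C)[Si](C)(C)C(C)(C)C)c2OC(c3ccccc3)(c3ccccc3)Oc12 | intermediate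
8 | [4-{[(tert-butyldimethylsilyl)(propan-2-yl)carbamoyl]oxy}-7-methoxy-2,2-diphenyl-1,3-benzodioxol-5-yl]lithium | COc1cc([Li])c(OC(=O)N(C(C)C)[Si](C)(C)C(C)(C)C)c2OC(c3ccccc3)(c3ccccc3)Oc12 | intermediate
9 | 7-methoxy-2,2-diphenyl-5-(trimethylsilyl)-1,3-benzodioxol-4-yl N-(tert-butyldimethylsilyl)-N-(propan-2-yl)carbamate | COc1cc([Si](C)(C)C)c(OC(=O)N(C(C)C)[Si](C)(C)C(C)(C)C)c2OC(c3ccccc3)(c3ccccc3)Oc12 | intermediate
10 | 7-methoxy-2,2-diphenyl-5-(trimethylsilyl)-1,3-benzodioxol-4-yl N-(propan-2-yl)carbamate | COc1cc([Si](C)(C)C)c(OC(=O)NC(C)C)c2OC(c3ccccc3)(c3ccccc3)Oc12 | intermediate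
11 | 7-methoxy-2,2-diphenyl-5-(trimethylsilyl)-1,3-benzodioxol-4-ol | COc1cc([Si](C)(C)C)c(O)c2OC(c3ccccc3)(c3ccccc3)Oc12 | intermediate
12 | 7-methoxy-2,2-diphenyl-5-(trimethylsilyl)-1,3-benzodioxol-4-yl trifluoromethanesulfonate | COc1cc([Si](C)(C)C)c(OS(=O)(=O)C(F)(F)F)c2OC(c3ccccc3)(c3ccccc3)Oc12 | intermediate
13 | 2-hydroxy-6-methoxybenzaldehyde | COc1cccc(O)c1C=O | starting material
14 | 2-(benzyloxy)-6-methoxybenzaldehyde | COc1cccc(OCc2ccccc2)c1C=O | intermediate
15 | 1-(benzyloxy)-2-ethynyl-3-methoxybenzene | COc1cccc(OCc2ccccc2)c1C#C | intermediate
16 | {[2-(benzyloxy)-6-methoxyphenyl]ethynyl}lithium | COc1cccc(OCc2ccccc2)c1C#C[Li] | intermediate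
17 | 3-[2-(benzyloxy)-6-methoxyphenyl]prop-2-ynoic acid | COc1cccc(OCc2ccccc2)c1C#CC(=O)O | intermediate
18 | 4,5-didehydro-7-methoxy-2,2-diphenyl-1,3-benzodioxole (aryne) | COC1=CC#CC2=C1OC(c1ccccc1)(c1ccccc1)O2 | intermediate
19 | 3-[2-(benzyloxy)-6-methoxyphenyl]-1-(5-hydroxy-7-methoxy-2,2-diphenyl-1,3-benzodioxol-4-yl)prop-2-yn-1-one | COc1cccc(OCc2ccccc2)c1C#CC(=O)c1c(O)cc(OC)c2OC(c3ccccc3)(c3ccccc3)Oc12 | intermediate
20 | 2-[2-(benzyloxy)-6-methoxyphenyl]-5,6-(diphenylmethylenedioxy)-7-methoxy-4H-chromen-4-one | COc1cccc(OCc2ccccc2)c1-c1cc(=O)c2c3OC(c4ccccc4)(c4ccccc4)Oc3c(OC)cc2o1 | intermediate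
21 | 2-[2-(benzyloxy)-6-methoxyphenyl]-5,6-dihydroxy-7-methoxy-4H-chromen-4-one | COc1cccc(OCc2ccccc2)c1-c1cc(=O)c2c(O)c(O)c(OC)cc2o1 | intermediate
22 | 6-(benzyloxy)-2-[2-(benzyloxy)-6-methoxyphenyl]-5-hydroxy-7-methoxy-4H-chromen-4-one | COc1cccc(OCc2ccccc2)c1-c1cc(=O)c2c(O)c(OCc3ccccc3)c(OC)cc2o1 | intermediate
23 | potassium 6-(benzyloxy)-2-[2-(benzyloxy)-6-methoxyphenyl]-5-hydroxy-7-methoxy-4-oxo-4H-chromen-8-yl sulfate | [K+].COc1cccc(OCc2ccccc2)c1-c1cc(=O)c2c(O)c(OCc3ccccc3)c(OC)c(OS(=O)(=O)[O-])c2o1 | intermediate
24 | 6-(benzyloxy)-2-[2-(benzyloxy)-6-methoxyphenyl]-5,8-dihydroxy-7-methoxy-4H-chromen-4-one | COc1cccc(OCc2ccccc2)c1-c1cc(=O)c2c(O)c(OCc3ccccc3)c(OC)c(O)c2o1 | intermediate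
25 | 6-(benzyloxy)-2-[2-(benzyloxy)-6-methoxyphenyl]-5-hydroxy-7,8-dimethoxy-4H-chromen-4-one | COc1cccc(OCc2ccccc2)c1-c1cc(=O)c2c(O)c(OCc3ccccc3)c(OC)c(OC)c2o1 | intermediate
26 | 5,6-dihydroxy-2-(2-hydroxy-6-methoxyphenyl)-7,8-dimethoxy-4H-chromen-4-one (5,6,2'-trihydroxy-7,8,6'-trimethoxyflavone) | COc1cccc(O)c1-c1cc(=O)c2c(O)c(O)c(OC)c(OC)c2o1 | target

## Step count and risks

Total step count: 14.
Longest linear sequence: 11 steps (steps 1–5, then 9–14); the ring B branch (steps 6–8) joins at step 9.

**Step 9 (key step).** Three processes could divert it:
- Protonation of the C4a aryl anion by the acid before acyl transfer would stop at simple O-arylation.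
- Thermal decarboxylation of the electron-rich propiolate at 125 °C would consume the acid partner.
- Closure of the ynone phenoxide could go 5-exo-dig, or stall, because the alkyne terminus carries a di-ortho-substituted aryl group.

Fallback: the aryne is kept but the three-carbon unit is built stepwise.
- Starting from 12, insertion into acetic acid under the same fluoride conditions (the simplest and best-behaved acid partner of this reaction type) should give 1-(5-hydroxy-7-methoxy-2,2-diphenyl-1,3-benzodioxol-4-yl)ethan-1-one F1.
- Claisen–Schmidt condensation of F1 with aldehyde 14 (KOH, EtOH) should give (E)-3-[2-(benzyloxy)-6-methoxyphenyl]-1-(5-hydroxy-7-methoxy-2,2-diphenyl-1,3-benzodioxol-4-yl)prop-2-en-1-one F2.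
- Oxidative cyclisation of this 2'-hydroxychalcone with catalytic iodine in hot DMSO returns to the route at 20.

**Step 12.** The persulfate oxidation may suffer from incomplete conversion, from opening of the pyranone in aqueous alkali, and from over-oxidation of the hydroquinone to the 5,8-quinone; modest conversion with recovery of 22 is typical of this reaction class.

Fallback: starting from 22, electrophilic bromination para to the 5-hydroxyl (NBS, MeCN, 0 °C) should give 6-(benzyloxy)-2-[2-(benzyloxy)-6-methoxyphenyl]-8-bromo-5-hydroxy-7-methoxy-4H-chromen-4-one F3. Copper-mediated methanolysis of the aryl bromide (NaOMe, CuBr, DMF/MeOH, 110 °C) then gives 25 directly and bypasses 24. The weakness of this alternative is possible competing bromination of ring B, which is why it is not the first choice.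

**Step 4.** Lithiation beside the methoxy group, anionic ortho-Fries migration of the carbamoyl group on warming, or addition of n-BuLi to the carbamate carbonyl would erode the silylation.

Fallback: a bromine–lithium exchange route from phenol 5.
- Amine-catalysed ortho-bromination (NBS, iPr2NH cat., CH2Cl2) should give 5-bromo-7-methoxy-2,2-diphenyl-1,3-benzodioxol-4-ol F4.
- Silylation with hexamethyldisilazane gives [(5-bromo-7-methoxy-2,2-diphenyl-1,3-benzodioxol-4-yl)oxy]trimethylsilane F5.
- n-BuLi at −78 °C triggers halogen–lithium exchange and 1,3-migration of silicon from oxygen to carbon (retro-Brook), giving the lithium salt of 11, which is triflated with Tf2O to return at 12.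

**Step 7.** The homologation may be slow or incomplete because the aldehyde is electron-rich and flanked by two ortho substituents.

Fallback: Corey–Fuchs chemistry from 14. CBr4/PPh3 in CH2Cl2 should give 1-(benzyloxy)-2-(2,2-dibromoethenyl)-3-methoxybenzene F6. Treatment with two equivalents of n-BuLi generates lithium acetylide 16, which is carboxylated with CO2 in the same flask to return at 17 without isolating 15.

## Further compounds

F1 | step 9 | 1-(5-hydroxy-7-methoxy-2,2-diphenyl-1,3-benzodioxol-4-yl)ethan-1-one | CC(=O)c1c(O)cc(OC)c2OC(c3ccccc3)(c3ccccc3)Oc12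
F2 | step 9 | (E)-3-[2-(benzyloxy)-6-methoxyphenyl]-1-(5-hydroxy-7-methoxy-2,2-diphenyl-1,3-benzodioxol-4-yl)prop-2-en-1-one | COc1cccc(OCc2ccccc2)c1/C=C/C(=O)c1c(O)cc(OC)c2OC(c3ccccc3)(c3ccccc3)Oc12
F3 | step 12 | 6-(benzyloxy)-2-[2-(benzyloxy)-6-methoxyphenyl]-8-bromo-5-hydroxy-7-methoxy-4H-chromen-4-one | COc1cccc(OCc2ccccc2)c1-c1cc(=O)c2c(O)c(OCc3ccccc3)c(OC)c(Br)c2o1
F4 | step 4 | 5-bromo-7-methoxy-2,2-diphenyl-1,3-benzodioxol-4-ol | COc1cc(Br)c(O)c2OC(c3ccccc3)(c3ccccc3)Oc12
F5 | step 4 | [(5-bromo-7-methoxy-2,2-diphenyl-1,3-benzodioxol-4-yl)oxy]trimethylsilane | COc1cc(Br)c(O[Si](C)(C)C)c2OC(c3ccccc3)(c3ccccc3)Oc12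
F6 | step 7 | 1-(benzyloxy)-2-(2,2-dibromoethenyl)-3-methoxybenzene | COc1cccc(OCc2ccccc2)c1C=C(Br)Br
A1 | alternative 1 | methyl 6-(benzyloxy)-2,5-dihydroxy-3,4-dimethoxybenzoate | COC(=O)c1c(O)c(OC)c(OC)c(O)c1OCc1ccccc1
A2 | alternative 2 | 3,2'-lactone of 5,6-(diphenylmethylenedioxy)-2'-hydroxy-7,8,6'-trimethoxyflavone-3-carboxylic acid | COc1cccc2OC(=O)c3c(oc4c(OC)c(OC)c5OC(c6ccccc6)(c6ccccc6)Oc5c4c3=O)-c12
A3 | alternative 3 | 2-[2-(benzyloxy)-6-methoxyphenyl]-5,7-dihydroxy-6,8-dimethoxy-4H-chromen-4-one | COc1cccc(OCc2ccccc2)c1-c1cc(=O)c2c(O)c(OC)c(O)c(OC)c2o1
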